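**Plan**
1. Numbering: decalin C1–C10 (ring A = C1–C5, C10; ring B = C5–C10), C11 = CHO on C9, C17 = CH3 on C8; dihydrofuran O–C15(OAc)–C14(on C8)–C13(=C16H–O), C12 = CH2OAc on C13.
2. Cuts: the two acetates and the C13=C16 enol ether go back to a 5-alkoxy-γ-lactone on C14; then C8–C14 and the ring B bond C6–C7 are cut together, leaving ring A with a C6 radical precursor and a C8(CH3)=C7H2 isopropenyl group on C9.
3. Enabling feature: C8 is a quaternary carbon bearing C17, between the C7 methylene and C14, so a 6-endo closure of ring B at C6–C7 produces the tertiary C8 radical exactly where a butenolide can be attached.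
4. Forward order: ring A with C5/C9/C10 comes from (−)-drimenol (its C7=C8 bond is cleaved, old C7 leaves as CO2, a new C7 is added by methylenation); ring B, C8 and C14 arise in step 5; the lactone is then reshaped into the acetoxy dihydrofuran.
5. Stereochemistry: C5, C9, C10 from drimenol; C8 by attack anti to the axial C10 methyl; C14 anti to the menthyloxy group of the (5S)-butenolide; C15 fixed trans to C14 on silylation of the lactol and retained in the final acetylation.

Key step: step 5

Remark: 1 and 7 are taken as purchasable compounds; 7 (the enantiomer of the common l-menthol-derived reagent) is otherwise obtained from 5-hydroxyfuran-2(5H)-one and (+)-menthol by acid-catalysed acetalisation and crystallisation.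

**Step 1**
Reactants: 1 (−)-drimenol
Product: 2 drimenyl pivalate
Conditions: t-BuCOCl, pyridine, DMAP (cat.), CH2Cl2, 0 °C to rt
Reagents that add atoms: pivaloyl chloride, CC(C)(C)C(=O)Cl
Why: DMAP-catalysed acylation of the primary C11 alcohol should give an ester that is inert to ozone, to radicals, to lithium amide at −78 °C and to aqueous acid, and that is removed later by hydride.

**Step 2**
Reactants: 2 drimenyl pivalate
Product: 4 seco keto acid, via seco keto aldehyde 3 (not isolated)
Conditions: O3, CH2Cl2, −78 °C; PPh3, −78 °C to rt; then t-BuOH/H2O, 2-methyl-2-butene, NaH2PO4, NaClO2, 0 °C to rt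
Reagents that add atoms: ozone, [O-][O+]=O; sodium chlorite, [Na+].[O-]Cl=O
Why: Ozonolysis should cleave the only alkene (C7=C8) to the C7 aldehyde and the C8 methyl ketone, and Pinnick oxidation in the same flask should convert the aldehyde to the acid before it can undergo intramolecular aldol reaction, with no stereocenter touched.

**Step 3**
Reactants: 4 seco keto acid
Product: 5 isopropenyl acid
Conditions: Zn, CH2Br2, TiCl4 (excess), THF/CH2Cl2, 0 °C to rt
Reagents that add atoms: dibromomethane, BrCBr
Why: The non-basic Lombardo–Takai methylenation should convert the methyl ketone into the C8(CH3)=C7H2 group without enolisation toward C9, so C9 is not epimerised and the β-pivaloyloxy group is not eliminated; the acid should be carried as its titanium carboxylate.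

**Step 4**
Reactants: 5 isopropenyl acid
Product: 6 N-(acyloxy)phthalimide of 5
Conditions: N-hydroxyphthalimide, i-PrN=C=N-i-Pr, DMAP (cat.), CH2Cl2, rt
Reagents that add atoms: N-hydroxyphthalimide, O=C1c2ccccc2C(=O)N1O
Why: Carbodiimide (Steglich-type) esterification should give the redox-active ester needed for reductive decarboxylation.

**Step 5**
Reactants: 6 N-(acyloxy)phthalimide of 5; 7 (5S)-5-(d-menthyloxy)furan-2(5H)-one
Product: 8 menthyloxy lactone adduct
Conditions: Ru(bpy)3(PF6)2 (1 mol %), Hantzsch ester (1.5 equiv), 7 (1.5 equiv), CH2Cl2 (0.02 M), blue LEDs, rt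
Reagents that add atoms: none
Why: Photoexcited Ru(bpy)3(PF6)2 is reduced by the Hantzsch ester and passes an electron to the phthalimide ester, which loses phthalimide anion and CO2 to give the primary C6 radical; this adds to the CH2 terminus (C7) of the isopropenyl group, the resulting tertiary C8 radical adds to C14 of butenolide 7, and the α-lactone radical is reduced by hydrogen transfer from the Hantzsch ester. The closest known reactions are the 6-endo radical closures of polyene cyclisations and the decarboxylative Giese coupling of tertiary radicals with 5-alkoxybutenolides, here run in one flask. Ring B closes in the 6-endo-trig mode through a chair transition state with both arms equatorial on ring A, which should give the trans-decalin. C8 is set because the butenolide approaches the ring B radical from the α-face, anti to the axial C10 methyl, so C14 becomes equatorial and C17 axial; C14 is set because addition occurs anti to the C15 menthyloxy group of 7. The step needs 6-endo over 5-exo closure, which the fully substituted internal alkene carbon C8 and the strain of a trans-fused five-membered ring should secure, and it needs ring closure before intermolecular addition, which dilution and the lower nucleophilicity of the primary radical should secure.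

**Step 6**
Reactants: 8 menthyloxy lactone adduct
Product: 9 hydroxy lactone (C15 lactol)
Conditions: CF3CO2H/H2O (4:1), 0 °C to rt
Reagents that add atoms: water, O
Why: Acid-catalysed acetal hydrolysis of the pseudo-ester should release the menthol auxiliary and leave C14 untouched, C15 becoming an equilibrating lactol.

**Step 7**
Reactants: 9 hydroxy lactone
Product: 10 C15 silyloxy lactone
Conditions: Et3SiCl, imidazole, DMF, 0 °C
Reagents that add atoms: chlorotriethylsilane, CC[Si](Cl)(CC)CC
Why: Silyl ether formation on the cyclic lactol should trap mainly the anomer with the silyloxy group trans to the bulky C14 substituent, which fixes C15 and gives an acetal that is later cleaved at the Si–O bond without ionising C15.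

**Step 8**
Reactants: 10 C15 silyloxy lactone
Product: 12 bis(silyl) lactone, via lithium aldolate 11 (not isolated)
Conditions: LiN(i-Pr)2, THF, −78 °C; CH2O (gas); then Et3SiCl, −78 to 0 °C
Reagents that add atoms: formaldehyde, C=O; chlorotriethylsilane, CC[Si](Cl)(CC)CC
Why: Lithium enolate aldol addition to monomeric formaldehyde should install C12 on C13 anti to the C14 substituent (this center becomes planar in step 10), and O-silylation in the same flask should prevent retro-aldol or β-elimination.

**Step 9**
Reactants: 12 bis(silyl) lactone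
Product: 13 C16 lactol
Conditions: i-Bu2AlH (1.15 equiv), CH2Cl2, −78 °C; aq. potassium sodium tartrate
Reagents that add atoms: none
Why: Partial reduction of the γ-lactone should stop at the lactol aluminate at −78 °C, the hindered pivalate reacting more slowly.

**Step 10**
Reactants: 13 C16 lactol
Product: 15 dihydrofuran pivalate, via C16 mesylate 14 (not isolated)
Conditions: MsCl, Et3N (excess), CH2Cl2, −40 to 40 °C
Reagents that add atoms: none
Why: Lactol dehydration by sulfonylation and amine-promoted elimination through the oxocarbenium ion can only remove H13, so it should give the C13=C16 enol ether with the C15 silyl acetal intact.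

**Step 11**
Reactants: 15 dihydrofuran pivalate
Product: 16 dihydrofuran alcohol
Conditions: i-Bu2AlH (2.5 equiv), CH2Cl2, −78 °C; aq. potassium sodium tartrate
Reagents that add atoms: none
Why: Reductive ester cleavage should free the C11 alcohol under conditions to which the enol ether and both silyl ethers are inert.

**Step 12**
Reactants: 16 dihydrofuran alcohol
Product: 17 dihydrofuran aldehyde
Conditions: Dess–Martin periodinane, pyridine, CH2Cl2, 0 °C to rt
Reagents that add atoms: none
Why: Buffered Dess–Martin oxidation should give the C11 aldehyde without acid that would ionise the silyl acetal, and the equatorial formyl group at C9 is the stable epimer.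

**Step 13**
Reactants: 17 dihydrofuran aldehyde
Product: 19 target, via lactol diol 18 (not isolated)
Conditions: Ac2O (10 equiv), Bu4NF (2.5 equiv, slow addition), THF, −40 to 0 °C
Reagents that add atoms: acetic anhydride, CC(=O)OC(C)=O
Why: Fluoride-triggered desilylative acylation cleaves both Si–O bonds (not the C15–O bond) and the excess anhydride should acetylate each alkoxide at once, so the C15 lactolate has no time to open or to lose water to a furan and its trans configuration is carried into the acetate.

**Compound list**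
1 | (−)-drimenol, [(1S,4aS,8aS)-2,5,5,8a-tetramethyl-1,4,4a,5,6,7,8,8a-octahydronaphthalen-1-yl]methanol | CC1=CC[C@H]2C(C)(C)CCC[C@]2(C)[C@H]1CO | starting material
2 | drimenyl pivalate (C11 pivalate of 1) | CC1=CC[C@H]2C(C)(C)CCC[C@]2(C)[C@H]1COC(=O)C(C)(C)C | intermediate
3 | seco keto aldehyde: ring A with C5–CH2–CHO and C10–C9H(CH2OPiv)(COCH3); C5, C9, C10 as in 1 | O=CC[C@H]1C(C)(C)CCC[C@]1(C)[C@H](C(C)=O)COC(=O)C(C)(C)C | intermediate (not isolated)
4 | seco keto acid: as 3 with CO2H in place of CHO | OC(=O)C[C@H]1C(C)(C)CCC[C@]1(C)[C@H](C(C)=O)COC(=O)C(C)(C)C | intermediate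
5 | isopropenyl acid: as 4 with C(CH3)=CH2 in place of COCH3 | OC(=O)C[C@H]1C(C)(C)CCC[C@]1(C)[C@H](C(C)=C)COC(=O)C(C)(C)C | intermediate
6 | N-(acyloxy)phthalimide of 5 | O=C(C[C@H]1C(C)(C)CCC[C@]1(C)[C@H](C(C)=C)COC(=O)C(C)(C)C)ON1C(=O)c2ccccc2C1=O | intermediate
7 | (5S)-5-{[(1S,2R,5S)-5-methyl-2-(propan-2-yl)cyclohexyl]oxy}furan-2(5H)-one | O=C1C=C[C@@H](O[C@H]2C[C@@H](C)CC[C@@H]2C(C)C)O1 | starting material
8 | menthyloxy lactone adduct: trans-decalin (5α-H, 9α-H, 10β-CH3, 8β-CH3) with C8 bonded to C14 of a (4R,5S)-5-menthyloxy-γ-butyrolactone on the α-face (C14/C15 trans), C11 pivalate | O=C1O[C@H](O[C@H]2C[C@@H](C)CC[C@@H]2C(C)C)[C@H](C1)[C@]1(C)CC[C@H]2C(C)(C)CCC[C@]2(C)[C@H]1COC(=O)C(C)(C)C | intermediate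
9 | hydroxy lactone: as 8 with OH at C15 (anomeric mixture) | O=C1OC(O)[C@H](C1)[C@]1(C)CC[C@H]2C(C)(C)CCC[C@]2(C)[C@H]1COC(=O)C(C)(C)C | intermediate
10 | C15 silyloxy lactone: as 8 with OSiEt3 at C15 (trans anomer drawn, expected major) | O=C1O[C@H](O[Si](CC)(CC)CC)[C@H](C1)[C@]1(C)CC[C@H]2C(C)(C)CCC[C@]2(C)[C@H]1COC(=O)C(C)(C)C | intermediate
11 | lithium aldolate: 10 with CH2OLi on C13, anti to the C14 substituent | O=C1O[C@H](O[Si](CC)(CC)CC)[C@H]([C@@H]1C[O-])[C@]1(C)CC[C@H]2C(C)(C)CCC[C@]2(C)[C@H]1COC(=O)C(C)(C)C.[Li+] | intermediate (not isolated)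
12 | bis(silyl) lactone: C12 and C15 triethylsilyl ethers, C11 pivalate | O=C1O[C@H](O[Si](CC)(CC)CC)[C@H]([C@@H]1CO[Si](CC)(CC)CC)[C@]1(C)CC[C@H]2C(C)(C)CCC[C@]2(C)[C@H]1COC(=O)C(C)(C)C | intermediate
13 | C16 lactol of 12 (C16 anomers) | OC1O[C@H](O[Si](CC)(CC)CC)[C@H]([C@@H]1CO[Si](CC)(CC)CC)[C@]1(C)CC[C@H]2C(C)(C)CCC[C@]2(C)[C@H]1COC(=O)C(C)(C)C | intermediate
14 | C16 mesylate of 13 | CS(=O)(=O)OC1O[C@H](O[Si](CC)(CC)CC)[C@H]([C@@H]1CO[Si](CC)(CC)CC)[C@]1(C)CC[C@H]2C(C)(C)CCC[C@]2(C)[C@H]1COC(=O)C(C)(C)C | intermediate (not isolated)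
15 | dihydrofuran pivalate: C13=C16 enol ether, C12 and C15 triethylsilyl ethers, C11 pivalate | CC[Si](CC)(CC)OCC1=CO[C@H](O[Si](CC)(CC)CC)[C@H]1[C@]1(C)CC[C@H]2C(C)(C)CCC[C@]2(C)[C@H]1COC(=O)C(C)(C)C | intermediate
16 | dihydrofuran alcohol: as 15 with free C11 OH | CC[Si](CC)(CC)OCC1=CO[C@H](O[Si](CC)(CC)CC)[C@H]1[C@]1(C)CC[C@H]2C(C)(C)CCC[C@]2(C)[C@H]1CO | intermediate
17 | dihydrofuran aldehyde: as 16 with C11 CHO | CC[Si](CC)(CC)OCC1=CO[C@H](O[Si](CC)(CC)CC)[C@H]1[C@]1(C)CC[C@H]2C(C)(C)CCC[C@]2(C)[C@H]1C=O | intermediate
18 | lactol diol (formed as its alkoxides): C12 OH and C15 OH | OCC1=CO[C@H](O)[C@H]1[C@]1(C)CC[C@H]2C(C)(C)CCC[C@]2(C)[C@H]1C=O | intermediate (not isolated)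
19 | CNP0170308.1, (5S,8R,9R,10S,14S,15R)-12,15-diacetoxy-15,16-epoxy-11,12-secospongi-13(16)-en-11-al | CC(=O)OCC1=CO[C@H](OC(C)=O)[C@H]1[C@]1(C)CC[C@H]2C(C)(C)CCC[C@]2(C)[C@H]1C=O | target

**Count and risks**
Total step count: 13. Longest linear sequence: 13 steps (1 to 19); 7 is brought in at step 5.

Steps most likely to fail:

Step 5. The primary C6 radical may be intercepted by the butenolide, or may shift a hydrogen from C11, before ring B closes; some 5-exo closure may occur; the tertiary radical may be reduced before it adds. The fallback sets out from 6 and returns at 8, with ring closure and fragment union done in two separate known operations. Decarboxylative 6-endo cyclisation with cobalt-mediated loss of hydrogen (Ru(bpy)3(PF6)2, Co(dmgH)2pyCl, blue LEDs) should give the exocyclic C8=C17 alkene albicanyl pivalate F1. Hydrogen-atom-transfer Giese coupling of F1 with 7 (Fe(acac)3, PhSiH3, EtOH/ethylene glycol, 60 °C) should then regenerate the same tertiary C8 radical and lead to 8.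

Step 13. The transient C15 lactolate may open with expulsion of the ring enolate, followed by C-protonation or dehydration to a furan, or may anomerise before it is acetylated. The fallback sets out from 13 and returns at 19; it installs both acetates on the saturated ring and forms the enol ether last.
- (PhS)2 and Bu3P in pyridine should give the C16 phenylthio acetal F3.
- i-Bu2AlH should give the C11 alcohol F4.
- Dess–Martin oxidation should give the C11 aldehyde F5.
- Ac2O/Bu4NF should give the 12,15-diacetate sulfide F6.
- m-CPBA (1 equiv, −78 °C) should give the sulfoxide F7.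
- Warming F7 with Et3N should cause syn-elimination toward H13 and give 19.

Step 10. The bis-acetal lactol may ring-open with loss of the silyl acetal, the anomeric chloride may persist, or elimination may run on to the furan. The fallback sets out from 12 and returns at 15 without a free lactol. One-flask reductive acetylation (i-Bu2AlH, −78 °C; then Ac2O, pyridine, DMAP) should give the C16 anomeric acetate F2. Selective ionisation of the acetate and loss of H13 (Me3SiOTf, i-Pr2NEt, CH2Cl2, −78 °C) should then give 15.

**Further compounds**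
F1 | step 5 | albicanyl pivalate (ring B closed, exocyclic C8=C17 alkene) | C=C1CC[C@H]2C(C)(C)CCC[C@]2(C)[C@H]1COC(=O)C(C)(C)C
F2 | step 10 | C16 anomeric acetate corresponding to lactol 13 | CC(=O)OC1O[C@H](O[Si](CC)(CC)CC)[C@H]([C@@H]1CO[Si](CC)(CC)CC)[C@]1(C)CC[C@H]2C(C)(C)CCC[C@]2(C)[C@H]1COC(=O)C(C)(C)C
F3 | step 13 | C16 phenylthio acetal (C12 and C15 silyl ethers, C11 pivalate) | c1ccccc1SC1O[C@H](O[Si](CC)(CC)CC)[C@H]([C@@H]1CO[Si](CC)(CC)CC)[C@]1(C)CC[C@H]2C(C)(C)CCC[C@]2(C)[C@H]1COC(=O)C(C)(C)C
F4 | step 13 | C11 alcohol of F3 | c1ccccc1SC1O[C@H](O[Si](CC)(CC)CC)[C@H]([C@@H]1CO[Si](CC)(CC)CC)[C@]1(C)CC[C@H]2C(C)(C)CCC[C@]2(C)[C@H]1CO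
F5 | step 13 | C11 aldehyde of F3 | c1ccccc1SC1O[C@H](O[Si](CC)(CC)CC)[C@H]([C@@H]1CO[Si](CC)(CC)CC)[C@]1(C)CC[C@H]2C(C)(C)CCC[C@]2(C)[C@H]1C=O
F6 | step 13 | 12,15-diacetate C16 sulfide | c1ccccc1SC1O[C@H](OC(C)=O)[C@H]([C@@H]1COC(C)=O)[C@]1(C)CC[C@H]2C(C)(C)CCC[C@]2(C)[C@H]1C=O
F7 | step 13 | sulfoxide of F6 | O=S(c1ccccc1)C1O[C@H](OC(C)=O)[C@H]([C@@H]1COC(C)=O)[C@]1(C)CC[C@H]2C(C)(C)CCC[C@]2(C)[C@H]1C=O
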